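The route rests on opening the dihydrofuran ring at O1–C2. It uses two features of the core: the C2 aryl group has an oxygen para to the benzylic carbon, so a C2 cation forms readily, and carbon C3a is ortho to both the C4 hydroxyl and the C7a oxygen, which are interchangeable in an open-chain, symmetric resorcinol. One mild acid treatment converts carbinol 10, whose only defined centre is the diaryl methine C3, into trans-dihydrobenzofuran 11, setting C2 from C3 whatever the carbinol configuration. Compound 10 comes from an enantioselective copper/palladium arylboration of a stilbene, with the phenols unmasked before the boronate is oxidised. Benzyl ethers are carried throughout for a mild final deprotection.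

Key step: step 6

Assumption: in step 4, L*·HBF4 is 1,3-dimesityl-4,5-diphenyl-4,5-dihydroimidazolium tetrafluoroborate; its sense of induction on 5 is assigned on a test scale and the antipode, (4R,5R) or (4S,5S), that gives the (1S) centre is used, while the boron- or hydroxyl-bearing carbon of 8, 9 and 10 is left undefined because step 6 erases it.

Step 1
Reactants: 1 methyl 4-bromo-3,5-dihydroxybenzoate
Product: 2 methyl 4-bromo-3,5-bis(methoxymethoxy)benzoate
Conditions: MOMCl, i-Pr2NEt, CH2Cl2, 0 °C to rt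
Reagents that add atoms: chloromethyl methyl ether, COCCl
Why: Williamson-type O-alkylation of the two acidic phenols gives small acetal ethers that tolerate base, copper and palladium and can later be removed with mild acid.

Step 2
Reactants: 3 3,4-bis(benzyloxy)benzaldehyde
Product: 4 1,2-bis(benzyloxy)-4-ethenylbenzene
Conditions: Ph3PCH3Br, KOtBu, THF, 0 °C to rt
Reagents that add atoms: methyltriphenylphosphonium bromide, C[P+](c1ccccc1)(c1ccccc1)c1ccccc1.[Br-]
Why: Wittig methylenation of an unhindered aryl aldehyde with the non-stabilised ylide should give the styrene cleanly.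

Step 3
Reactants: 2 methyl 4-bromo-3,5-bis(methoxymethoxy)benzoate; 4 1,2-bis(benzyloxy)-4-ethenylbenzene
Product: 5 methyl 4-{(E)-2-[3,4-bis(benzyloxy)phenyl]ethenyl}-3,5-bis(methoxymethoxy)benzoate
Conditions: Pd(OAc)2 (5 mol %), (t-Bu)3P·HBF4 (10 mol %), Cy2NMe, 1,4-dioxane, 90 °C
Reagents that add atoms: none
Why: Heck reaction, in which the ester-activated aryl bromide adds to zerovalent palladium, the styrene inserts with the aryl group at its terminal carbon and syn β-hydride elimination gives the E-stilbene; the bulky electron-rich phosphine copes with the two ortho alkoxy groups.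

Step 4
Reactants: 5 methyl 4-{(E)-2-[3,4-bis(benzyloxy)phenyl]ethenyl}-3,5-bis(methoxymethoxy)benzoate; 6 1,3-bis(benzyloxy)-5-bromobenzene; 7 bis(pinacolato)diboron
Product: 8 methyl 4-{(1S)-2-[3,4-bis(benzyloxy)phenyl]-1-[3,5-bis(benzyloxy)phenyl]-2-(4,4,5,5-tetramethyl-1,3,2-dioxaborolan-2-yl)ethyl}-3,5-bis(methoxymethoxy)benzoate
Conditions: CuCl (10 mol %), L*·HBF4 (11 mol %), Pd(OAc)2 (3 mol %), RuPhos (6 mol %), NaOtBu (1.5 equiv, premixed with 7), THF/toluene, rt
Reagents that add atoms: none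
Why: Copper/palladium-cooperative arylboration of an alkenyl arene, in which the chiral NHC–Cu–Bpin species should add across the E-alkene with boron on the carbon next to the electron-rich catechol ring and copper on the carbon next to the ester-bearing ring (better carbanion stabilisation, boron kept away from the di-ortho-substituted ring), so that catalyst-controlled facial selectivity sets the C1 centre before stereospecific transmetalation to ArPdBr and reductive elimination; syn addition would give the (1S,2R) adduct, but the configuration at the boron-bearing carbon does not matter.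

Step 5
Reactants: 8 methyl 4-{(1S)-2-[3,4-bis(benzyloxy)phenyl]-1-[3,5-bis(benzyloxy)phenyl]-2-(4,4,5,5-tetramethyl-1,3,2-dioxaborolan-2-yl)ethyl}-3,5-bis(methoxymethoxy)benzoate
Product: 10 methyl 4-{(1S)-2-[3,4-bis(benzyloxy)phenyl]-1-[3,5-bis(benzyloxy)phenyl]-2-hydroxyethyl}-3,5-dihydroxybenzoate (C2 epimers), via bis-phenol boronate 9 (not isolated)
Conditions: HCl (1.25 M in MeOH), THF, 40 °C; evaporate; then 30% aq H2O2, aq NaHCO3, THF, 0 °C to rt
Reagents that add atoms: hydrogen peroxide, OO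
Why: Acid-catalysed acetal cleavage of the aryl MOM ethers leaves the C–B bond intact, and peroxide oxidation of the boronate (1,2-shift from boron to oxygen with retention) then reveals the carbinol, so the ionisable benzylic alcohol is never exposed to acid while the phenols are still masked and the C1 centre is untouched.

Step 6
Reactants: 10 methyl 4-{(1S)-2-[3,4-bis(benzyloxy)phenyl]-1-[3,5-bis(benzyloxy)phenyl]-2-hydroxyethyl}-3,5-dihydroxybenzoate (C2 epimers)
Product: 11 methyl (2S,3S)-2-[3,4-bis(benzyloxy)phenyl]-3-[3,5-bis(benzyloxy)phenyl]-4-hydroxy-2,3-dihydro-1-benzofuran-6-carboxylate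
Conditions: TsOH·H2O (10 mol %), CH2Cl2 (dilute), 0 °C to rt
Reagents that add atoms: none
Why: Acid protonates the C2 hydroxyl and water leaves to give a benzylic cation delocalised onto the para benzyloxy oxygen (a quinone-methide-like oxocarbenium ion), the same ion from both carbinol epimers, so the step is stereoconvergent. The closest known reaction type is the acid-mediated cyclodehydration of 2-(2-hydroxyaryl)-1-arylethanols, that is, phenol trapping of para-quinone-methide-type cations to trans-2-aryl-2,3-dihydrobenzofurans. The ring closes in a 5-exo-trig mode when either of the two homotopic phenol oxygens ortho to C3a attacks cationic C2, forming O1–C2. The new C2 centre is controlled by the fixed C3 centre: the C2 aryl ends anti to the C3 aryl, kinetically through the rotamer that keeps the two aryl groups apart and thermodynamically because O1–C2 can re-ionise under the acid. The step needs ring closure to outrun loss of the C3 hydrogen (elimination to a triarylethylene, whose re-protonation would erode the C3 configuration) and to avoid ionisation at C3; the phenol held next to C2, the para ester that destabilises positive charge at C3, and catalytic acid at low temperature should secure this.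

Step 7
Reactants: 11 methyl (2S,3S)-2-[3,4-bis(benzyloxy)phenyl]-3-[3,5-bis(benzyloxy)phenyl]-4-hydroxy-2,3-dihydro-1-benzofuran-6-carboxylate
Product: 12 (2S,3S)-2-[3,4-bis(benzyloxy)phenyl]-3-[3,5-bis(benzyloxy)phenyl]-6-(hydroxymethyl)-2,3-dihydro-1-benzofuran-4-ol
Conditions: i-Bu2AlH (5 equiv), CH2Cl2, −78 to 0 °C; aq KNa tartrate
Reagents that add atoms: none
Why: Aluminium hydride reduction of the aryl ester to the benzylic alcohol, with the first equivalent consumed by the free phenol and the benzyl ethers and the cyclic benzylic ether inert to the reagent.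

Step 8
Reactants: 12 (2S,3S)-2-[3,4-bis(benzyloxy)phenyl]-3-[3,5-bis(benzyloxy)phenyl]-6-(hydroxymethyl)-2,3-dihydro-1-benzofuran-4-ol
Product: 13 (2S,3S)-2-[3,4-bis(benzyloxy)phenyl]-3-[3,5-bis(benzyloxy)phenyl]-4-hydroxy-2,3-dihydro-1-benzofuran-6-carbaldehyde
Conditions: MnO2 (activated, excess), CH2Cl2, rt
Reagents that add atoms: none
Why: Heterogeneous MnO2 oxidation is selective for the primary benzylic alcohol and stops at the aldehyde; the phenol is meta to the carbinol and cannot form a quinone methide, and C2/C3 are not affected.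

Step 9
Reactants: 14 4-(chloromethyl)-1,2-bis(benzyloxy)benzene; 15 triethyl phosphite
Product: 16 diethyl {[3,4-bis(benzyloxy)phenyl]methyl}phosphonate
Conditions: neat, 140 °C
Reagents that add atoms: none
Why: Michaelis–Arbuzov reaction of a benzylic chloride with the phosphite, driven by loss of volatile chloroethane.

Step 10
Reactants: 13 (2S,3S)-2-[3,4-bis(benzyloxy)phenyl]-3-[3,5-bis(benzyloxy)phenyl]-4-hydroxy-2,3-dihydro-1-benzofuran-6-carbaldehyde; 16 diethyl {[3,4-bis(benzyloxy)phenyl]methyl}phosphonate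
Product: 17 (2S,3S)-2-[3,4-bis(benzyloxy)phenyl]-3-[3,5-bis(benzyloxy)phenyl]-6-{(E)-2-[3,4-bis(benzyloxy)phenyl]ethenyl}-2,3-dihydro-1-benzofuran-4-ol
Conditions: KOtBu (3 equiv), THF, 0 °C to rt
Reagents that add atoms: none
Why: Horner–Wadsworth–Emmons olefination with a semi-stabilised benzylic phosphonate anion should give the E-alkene; the extra base covers the phenol, whose phenoxide is meta to the aldehyde and does not deactivate it, and neither C2 nor C3 carries an acidic hydrogen.

Step 11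
Reactants: 17 (2S,3S)-2-[3,4-bis(benzyloxy)phenyl]-3-[3,5-bis(benzyloxy)phenyl]-6-{(E)-2-[3,4-bis(benzyloxy)phenyl]ethenyl}-2,3-dihydro-1-benzofuran-4-ol
Product: 18 (2S,3S)-2-(3,4-dihydroxyphenyl)-3-(3,5-dihydroxyphenyl)-6-[(E)-2-(3,4-dihydroxyphenyl)ethenyl]-2,3-dihydro-1-benzofuran-4-ol
Conditions: BCl3 (1 M in CH2Cl2, 20 equiv), C6HMe5 (20 equiv), CH2Cl2, −78 °C; MeOH quench
Reagents that add atoms: none
Why: Lewis-acid cleavage of the six aryl benzyl ethers at low temperature, with pentamethylbenzene trapping the benzyl cations by Friedel–Crafts benzylation so that the stilbene and the electron-rich rings are not alkylated; any transient opening of O1–C2 should reclose to the more stable trans ring.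

Compound list
1 | methyl 4-bromo-3,5-dihydroxybenzoate | COC(=O)c1cc(O)c(Br)c(O)c1 | starting material
2 | methyl 4-bromo-3,5-bis(methoxymethoxy)benzoate | COCOc1cc(C(=O)OC)cc(OCOC)c1Br | intermediate
3 | 3,4-bis(benzyloxy)benzaldehyde | O=Cc1ccc(OCc2ccccc2)c(OCc2ccccc2)c1 | starting material
4 | 1,2-bis(benzyloxy)-4-ethenylbenzene | C=Cc1ccc(OCc2ccccc2)c(OCc2ccccc2)c1 | intermediate
5 | methyl 4-{(E)-2-[3,4-bis(benzyloxy)phenyl]ethenyl}-3,5-bis(methoxymethoxy)benzoate | COC(=O)c1cc(OCOC)c(/C=C/c2ccc(OCc3ccccc3)c(OCc3ccccc3)c2)c(OCOC)c1 | intermediate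
6 | 1,3-bis(benzyloxy)-5-bromobenzene | Brc1cc(OCc2ccccc2)cc(OCc2ccccc2)c1 | starting material
7 | bis(pinacolato)diboron | CC1(C)OB(B2OC(C)(C)C(C)(C)O2)OC1(C)C | starting material
8 | methyl 4-{(1S)-2-[3,4-bis(benzyloxy)phenyl]-1-[3,5-bis(benzyloxy)phenyl]-2-(4,4,5,5-tetramethyl-1,3,2-dioxaborolan-2-yl)ethyl}-3,5-bis(methoxymethoxy)benzoate (C2 open; 2R expected from syn addition) | c1ccccc1COc1cc(OCc2ccccc2)cc([C@H](C(B2OC(C)(C)C(C)(C)O2)c2ccc(OCc3ccccc3)c(OCc3ccccc3)c2)c2c(OCOC)cc(C(=O)OC)cc2OCOC)c1 | intermediate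
9 | methyl 4-{(1S)-2-[3,4-bis(benzyloxy)phenyl]-1-[3,5-bis(benzyloxy)phenyl]-2-(4,4,5,5-tetramethyl-1,3,2-dioxaborolan-2-yl)ethyl}-3,5-dihydroxybenzoate (C2 open) | c1ccccc1COc1cc(OCc2ccccc2)cc([C@H](C(B2OC(C)(C)C(C)(C)O2)c2ccc(OCc3ccccc3)c(OCc3ccccc3)c2)c2c(O)cc(C(=O)OC)cc2O)c1 | intermediate (not isolated)
10 | methyl 4-{(1S)-2-[3,4-bis(benzyloxy)phenyl]-1-[3,5-bis(benzyloxy)phenyl]-2-hydroxyethyl}-3,5-dihydroxybenzoate (C2 epimers) | c1ccccc1COc1cc(OCc2ccccc2)cc([C@H](C(O)c2ccc(OCc3ccccc3)c(OCc3ccccc3)c2)c2c(O)cc(C(=O)OC)cc2O)c1 | intermediate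
11 | methyl (2S,3S)-2-[3,4-bis(benzyloxy)phenyl]-3-[3,5-bis(benzyloxy)phenyl]-4-hydroxy-2,3-dihydro-1-benzofuran-6-carboxylate | c1ccccc1COc1cc(OCc2ccccc2)cc([C@H]2c3c(O)cc(C(=O)OC)cc3O[C@@H]2c2ccc(OCc3ccccc3)c(OCc3ccccc3)c2)c1 | intermediate
12 | (2S,3S)-2-[3,4-bis(benzyloxy)phenyl]-3-[3,5-bis(benzyloxy)phenyl]-6-(hydroxymethyl)-2,3-dihydro-1-benzofuran-4-ol | c1ccccc1COc1cc(OCc2ccccc2)cc([C@H]2c3c(O)cc(CO)cc3O[C@@H]2c2ccc(OCc3ccccc3)c(OCc3ccccc3)c2)c1 | intermediate
13 | (2S,3S)-2-[3,4-bis(benzyloxy)phenyl]-3-[3,5-bis(benzyloxy)phenyl]-4-hydroxy-2,3-dihydro-1-benzofuran-6-carbaldehyde | c1ccccc1COc1cc(OCc2ccccc2)cc([C@H]2c3c(O)cc(C=O)cc3O[C@@H]2c2ccc(OCc3ccccc3)c(OCc3ccccc3)c2)c1 | intermediate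
14 | 4-(chloromethyl)-1,2-bis(benzyloxy)benzene | ClCc1ccc(OCc2ccccc2)c(OCc2ccccc2)c1 | starting material
15 | triethyl phosphite | CCOP(OCC)OCC | starting material
16 | diethyl {[3,4-bis(benzyloxy)phenyl]methyl}phosphonate | CCOP(=O)(Cc1ccc(OCc2ccccc2)c(OCc2ccccc2)c1)OCC | intermediate
17 | (2S,3S)-2-[3,4-bis(benzyloxy)phenyl]-3-[3,5-bis(benzyloxy)phenyl]-6-{(E)-2-[3,4-bis(benzyloxy)phenyl]ethenyl}-2,3-dihydro-1-benzofuran-4-ol | c1ccccc1COc1cc(OCc2ccccc2)cc([C@H]2c3c(O)cc(/C=C/c4ccc(OCc5ccccc5)c(OCc5ccccc5)c4)cc3O[C@@H]2c2ccc(OCc3ccccc3)c(OCc3ccccc3)c2)c1 | intermediate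
18 | (2S,3S)-2-(3,4-dihydroxyphenyl)-3-(3,5-dihydroxyphenyl)-6-[(E)-2-(3,4-dihydroxyphenyl)ethenyl]-2,3-dihydro-1-benzofuran-4-ol | Oc1cc(O)cc([C@H]2c3c(O)cc(/C=C/c4ccc(O)c(O)c4)cc3O[C@@H]2c2ccc(O)c(O)c2)c1 | target

Total steps: 11. Longest linear sequence: 9 (steps 1, 3, 4, 5, 6, 7, 8, 10, 11 from 1; the same length from 3 via step 2).

Steps most likely to fail

Step 4 (arylboration). The borylcupration of the hindered, ester-bearing stilbene may be slow, and copper may be placed partly at the catechol-side carbon. Facial selectivity may be insufficient, and direct borylation of 6 or alkoxide exchange at the methyl ester may compete. The fallback is a stepwise carbanion route with resolution, setting out from 2 and 3 and returning at 11. Negishi coupling of 2 with [3,5-bis(benzyloxy)phenyl]methylzinc bromide F1 (from commercial 3,5-bis(benzyloxy)benzyl bromide and Zn/LiCl; Pd(OAc)2, SPhos, THF) should give the diarylmethane methyl 4-{[3,5-bis(benzyloxy)phenyl]methyl}-3,5-bis(methoxymethoxy)benzoate F2. Its doubly benzylic CH2, which is para to the ester, would be deprotonated with LiN(i-Pr)2 at −78 °C and the anion added to aldehyde 3, giving the racemic carbinol methyl 4-{2-[3,4-bis(benzyloxy)phenyl]-1-[3,5-bis(benzyloxy)phenyl]-2-hydroxyethyl}-3,5-bis(methoxymethoxy)benzoate F3. Methanolic HCl would then remove the MOM groups and close the ring by the same cationic cyclisation; loss of configuration is immaterial for racemic material. This gives 11 together with its enantiomer methyl (2R,3R)-2-[3,4-bis(benzyloxy)phenyl]-3-[3,5-bis(benzyloxy)phenyl]-4-hydroxy-2,3-dihydro-1-benzofuran-6-carboxylate F4, and preparative chromatography on a chiral stationary phase would deliver 11.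

Step 6 (key cyclisation). The cation may lose the C3 hydrogen before it is trapped, which would erode enantiopurity through the triarylethylene. The trans preference may be incomplete, and intermolecular Friedel–Crafts alkylation may appear if the solution is too concentrated. The fallback runs from 10 to 11 by Mitsunobu cyclodehydration (PPh3, diisopropyl azodicarboxylate, THF, 0 °C) of the (1S,2R) epimer of 10. This is the epimer expected from syn arylboration and stereoretentive oxidation; any (2S) epimer would be removed by chromatography first. A phenol displaces the activated hydroxyl with inversion under neutral conditions, which gives the same trans (2S,3S) ring without a free cation; no new compound is made (F0).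

Step 11 (global debenzylation). The Lewis acid may ionise O1–C2, with capture of the cation by the scavenger or elimination. Cleavage of all six ethers may be incomplete, and the catechols may oxidise in air on work-up. The fallback exchanges the protecting groups before the alkene exists, setting out from 11 and returning at 18. Hydrogenolysis (H2, Pd/C, EtOAc/MeOH) should give methyl (2S,3S)-2-(3,4-dihydroxyphenyl)-3-(3,5-dihydroxyphenyl)-4-hydroxy-2,3-dihydro-1-benzofuran-6-carboxylate F5. Silylation (TBSCl, imidazole, DMF) would give methyl (2S,3S)-2-[3,4-bis(tert-butyldimethylsilyloxy)phenyl]-3-[3,5-bis(tert-butyldimethylsilyloxy)phenyl]-4-(tert-butyldimethylsilyloxy)-2,3-dihydro-1-benzofuran-6-carboxylate F6. Reduction with i-Bu2AlH would give the benzylic alcohol [(2S,3S)-2-[3,4-bis(tert-butyldimethylsilyloxy)phenyl]-3-[3,5-bis(tert-butyldimethylsilyloxy)phenyl]-4-(tert-butyldimethylsilyloxy)-2,3-dihydro-1-benzofuran-6-yl]methanol F7, and MnO2 would give the corresponding 6-carbaldehyde F8. Horner–Wadsworth–Emmons olefination (NaH, THF) with separately prepared diethyl {[3,4-bis(tert-butyldimethylsilyloxy)phenyl]methyl}phosphonate F9 would give the heptakis(tert-butyldimethylsilyl) ether of 18 F10. Buffered fluoride (Bu4NF, AcOH, THF, 0 °C) would then release 18 without any Lewis acid.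

Further compounds
F1 | step 4 | [3,5-bis(benzyloxy)phenyl]methylzinc bromide | Br[Zn]Cc1cc(OCc2ccccc2)cc(OCc2ccccc2)c1
F2 | step 4 | methyl 4-{[3,5-bis(benzyloxy)phenyl]methyl}-3,5-bis(methoxymethoxy)benzoate | COC(=O)c1cc(OCOC)c(Cc2cc(OCc3ccccc3)cc(OCc3ccccc3)c2)c(OCOC)c1
F3 | step 4 | methyl 4-{2-[3,4-bis(benzyloxy)phenyl]-1-[3,5-bis(benzyloxy)phenyl]-2-hydroxyethyl}-3,5-bis(methoxymethoxy)benzoate (racemic, both diastereomers) | COC(=O)c1cc(OCOC)c(C(c2cc(OCc3ccccc3)cc(OCc3ccccc3)c2)C(O)c2ccc(OCc3ccccc3)c(OCc3ccccc3)c2)c(OCOC)c1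
F4 | step 4 | methyl (2R,3R)-2-[3,4-bis(benzyloxy)phenyl]-3-[3,5-bis(benzyloxy)phenyl]-4-hydroxy-2,3-dihydro-1-benzofuran-6-carboxylate | c1ccccc1COc1cc(OCc2ccccc2)cc([C@@H]2c3c(O)cc(C(=O)OC)cc3O[C@H]2c2ccc(OCc3ccccc3)c(OCc3ccccc3)c2)c1
F0 | step 6 | none | none
F5 | step 11 | methyl (2S,3S)-2-(3,4-dihydroxyphenyl)-3-(3,5-dihydroxyphenyl)-4-hydroxy-2,3-dihydro-1-benzofuran-6-carboxylate | Oc1cc(O)cc([C@H]2c3c(O)cc(C(=O)OC)cc3O[C@@H]2c2ccc(O)c(O)c2)c1
F6 | step 11 | methyl (2S,3S)-2-[3,4-bis(tert-butyldimethylsilyloxy)phenyl]-3-[3,5-bis(tert-butyldimethylsilyloxy)phenyl]-4-(tert-butyldimethylsilyloxy)-2,3-dihydro-1-benzofuran-6-carboxylate | CC(C)(C)[Si](C)(C)Oc1cc(O[Si](C)(C)C(C)(C)C)cc([C@H]2c3c(O[Si](C)(C)C(C)(C)C)cc(C(=O)OC)cc3O[C@@H]2c2ccc(O[Si](C)(C)C(C)(C)C)c(O[Si](C)(C)C(C)(C)C)c2)c1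
F7 | step 11 | [(2S,3S)-2-[3,4-bis(tert-butyldimethylsilyloxy)phenyl]-3-[3,5-bis(tert-butyldimethylsilyloxy)phenyl]-4-(tert-butyldimethylsilyloxy)-2,3-dihydro-1-benzofuran-6-yl]methanol | CC(C)(C)[Si](C)(C)Oc1cc(O[Si](C)(C)C(C)(C)C)cc([C@H]2c3c(O[Si](C)(C)C(C)(C)C)cc(CO)cc3O[C@@H]2c2ccc(O[Si](C)(C)C(C)(C)C)c(O[Si](C)(C)C(C)(C)C)c2)c1
F8 | step 11 | (2S,3S)-2-[3,4-bis(tert-butyldimethylsilyloxy)phenyl]-3-[3,5-bis(tert-butyldimethylsilyloxy)phenyl]-4-(tert-butyldimethylsilyloxy)-2,3-dihydro-1-benzofuran-6-carbaldehyde | CC(C)(C)[Si](C)(C)Oc1cc(O[Si](C)(C)C(C)(C)C)cc([C@H]2c3c(O[Si](C)(C)C(C)(C)C)cc(C=O)cc3O[C@@H]2c2ccc(O[Si](C)(C)C(C)(C)C)c(O[Si](C)(C)C(C)(C)C)c2)c1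
F9 | step 11 | diethyl {[3,4-bis(tert-butyldimethylsilyloxy)phenyl]methyl}phosphonate | CCOP(=O)(Cc1ccc(O[Si](C)(C)C(C)(C)C)c(O[Si](C)(C)C(C)(C)C)c1)OCC
F10 | step 11 | heptakis(tert-butyldimethylsilyl) ether of 18 | CC(C)(C)[Si](C)(C)Oc1cc(O[Si](C)(C)C(C)(C)C)cc([C@H]2c3c(O[Si](C)(C)C(C)(C)C)cc(/C=C/c4ccc(O[Si](C)(C)C(C)(C)C)c(O[Si](C)(C)C(C)(C)C)c4)cc3O[C@@H]2c2ccc(O[Si](C)(C)C(C)(C)C)c(O[Si](C)(C)C(C)(C)C)c2)c1
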